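**Plan** (germacrane numbering)
1. The carbocycle is C1–C10. C1=C10 bears C14 (CO2Me). C2–C3 is the epoxide and C4(C15H3)=C5 the second olefin. The lactone is O6–C12(=O)–C11(=C13H2)–C7. O8 carries the epoxyangelate and O9 the (R)-2-methylbutanoate.
2. Enabling feature: C14 on C10 and O8 on C8 flank C9 in a 1,3 relation, so C14(=O)–O8 can act as a temporary two-atom bridge. Nine ring carbons (C10, C1–C8) are first closed with this bridge to an 11-membered lactone. C9 stays outside that ring as a formyl group on C8, and C10 carries iodine.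
3. Retrosynthetic cuts, in order: O8–acyl (with inversion), C14–O8 (bridge, MeOH), O9–acyl, C9–C10 (key step: transannular Nozaki–Hiyama–Kishi, 11 → 10), C14–O8 (lactonisation), C7–C8 (Barbier), C7=C11 (RCM), C6–C7 (vinylzinc), C1=C10 (iodo-Wittig), C3–C4 (Sonogashira).
4. Forward ring order: epoxide → butenolide → α-methylene-γ-lactone → 11-membered lactone → ten-membered carbocycle plus bridging γ-lactone → bridge opened.
5. Stereochemistry: both ring-cis olefins are fixed on open chains (Red-Al/I2; iodo-ylide). C2/C3 come from a Sharpless epoxidation and C6 from a catalyst-controlled vinylation. C7 follows from C6. C8 is made epimeric on purpose, steers C9 in the key step, and is inverted in the last step. The side chains come from the (R)-acid and a second Sharpless epoxidation.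

Key step: step 19

Remark: the target is read as 2R,3S,6R,7S,8S,9S with an (R)-2-methylbutanoate and a (2S,3S)-epoxyangelate. Compounds 1, 4, 14, 19, 25 and 28 are taken as commercial.

**Step 1**
Reactants: 1 but-2-yn-1-ol
Product: 2 (Z)-3-iodobut-2-en-1-ol (I cis to CH2OH)
Conditions: Red-Al, THF, 0 °C to rt; then I2, −78 to 0 °C
Reagents that add atoms: iodine, II
Why: Hydroxyl-directed trans-hydroalumination puts aluminium on the distal carbon (C4) cis to the CH2OH group and iodinolysis goes with retention, so whatever replaces iodine (C3) will be cis to C6.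

**Step 2**
Reactants: 2 (Z)-3-iodobut-2-en-1-ol
Product: 3 TBS ether of 2
Conditions: TBSCl, imidazole, CH2Cl2, rt
Reagents that add atoms: tert-butyldimethylsilyl chloride, CC(C)(C)[Si](C)(C)Cl
Why: Standard silylation masks O6, so that only the later C1 hydroxyl can direct the epoxidation.

**Step 3**
Reactants: 3 TBS ether of 2; 4 prop-2-yn-1-ol
Product: 5 (4Z)-6-(tert-butyldimethylsilyloxy)-4-methylhex-4-en-2-yn-1-ol
Conditions: PdCl2(PPh3)2 (cat.), CuI (cat.), i-Pr2NH, THF, rt
Reagents that add atoms: none
Why: Sonogashira coupling of an alkenyl iodide proceeds with retention and forms C3–C4 without touching the Z geometry of C4=C5.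

**Step 4**
Reactants: 5 (4Z)-enynol
Product: 6 (2Z,4Z)-6-(tert-butyldimethylsilyloxy)-4-methylhexa-2,4-dien-1-ol
Conditions: Zn(Cu/Ag), MeOH/H2O, rt
Reagents that add atoms: none
Why: Activated zinc semireduces only the conjugated, hydroxyl-flanked triple bond by syn delivery of two hydrogens, which gives the Z olefin C2=C3.

**Step 5**
Reactants: 6 (2Z,4Z)-dienol
Product: 7 [(2R,3S)-3-[(2Z)-4-(tert-butyldimethylsilyloxy)but-2-en-2-yl]oxiran-2-yl]methanol (cis-epoxide, C2/C3 as in 32)
Conditions: Ti(Oi-Pr)4 (cat.), D-(−)-DET (cat.), t-BuOOH, 4 Å MS, CH2Cl2, −20 °C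
Reagents that add atoms: tert-butyl hydroperoxide, CC(C)(C)OO
Why: Sharpless asymmetric epoxidation acts only on the allylic-alcohol double bond; D-(−)-DET delivers oxygen to the face that gives C2 (R) and C3 (S), and the cis geometry is carried over from the Z olefin.

**Step 6**
Reactants: 7 cis-epoxy alcohol
Product: 8 cis-epoxy aldehyde (C1 = CHO; C2, C3 unchanged)
Conditions: Dess–Martin periodinane, pyridine, CH2Cl2, 0 °C
Reagents that add atoms: none
Why: Buffered Dess–Martin oxidation stops at the aldehyde and is mild enough not to epimerise C2 or open the vinyl epoxide.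

**Step 7**
Reactants: 8 cis-epoxy aldehyde
Product: 9 methyl (Z)-2-iodo-3-[cis-epoxide of 8]prop-2-enoate, O6-TBS (C2 cis to I, trans to CO2Me)
Conditions: Ph3P=CHCO2Me, NIS, CH2Cl2, −20 °C; then 8, −20 °C to rt
Reagents that add atoms: methyl (triphenylphosphoranylidene)acetate, COC(=O)C=P(c1ccccc1)(c1ccccc1)c1ccccc1; N-iodosuccinimide, O=C1CCC(=O)N1I
Why: Wittig olefination with the stabilised α-iodo ylide gives the (Z)-α-iodoacrylate, in which iodine holds the place cis to C2 that C9 will take.

**Step 8**
Reactants: 9 iodoenoate TBS ether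
Product: 10 iodoenoate allylic alcohol (free O6–H)
Conditions: TBAF, AcOH (1:1), THF, 0 °C
Reagents that add atoms: none
Why: Buffered fluoride cleaves the primary allylic silyl ether under nearly neutral conditions that spare the epoxide, ester and iodide.

**Step 9**
Reactants: 10 iodoenoate allylic alcohol
Product: 11 iodoenoate (Z)-enal (C6 = CHO)
Conditions: Dess–Martin periodinane, pyridine, CH2Cl2, 0 °C
Reagents that add atoms: none
Why: Neutral oxidation of the allylic alcohol gives the trisubstituted Z-enal without acid or base that could isomerise it.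

**Step 10**
Reactants: 11 iodoenoate (Z)-enal
Product: 12 (6S)-divinyl carbinol methyl ester (C6 as in 32; vinyl = C7)
Conditions: divinylzinc, (−)-MIB (10 mol %), toluene, −20 °C
Reagents that add atoms: divinylzinc, C=C[Zn]C=C
Why: In this amino-alcohol-catalysed alkenylzinc addition the ligand directs the vinyl group to the Si face of the aldehyde and sets C6 under catalyst control, while the ester, iodide and epoxide are inert to the zinc reagent.

**Step 11**
Reactants: 12 (6S)-divinyl carbinol methyl ester
Product: 13 (6S)-hydroxy acid (C14 = CO2H)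
Conditions: LiOH, THF/H2O, 0 °C to rt; then aq KHSO4 to pH 4
Reagents that add atoms: lithium hydroxide, [Li+].[OH-]
Why: Saponification is done here because no lactone is yet present, so the C14 acid is freed without any risk of translactonisation later.

**Step 12**
Reactants: 14 2-(bromomethyl)acrylic acid
Product: 15 2-(bromomethyl)acryloyl chloride
Conditions: (COCl)2, DMF (cat.), CH2Cl2, 0 °C to rt
Reagents that add atoms: oxalyl chloride, O=C(Cl)C(=O)Cl
Why: Acid chloride formation through the Vilsmeier-type intermediate leaves the allylic bromide untouched.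

**Step 13**
Reactants: 13 (6S)-hydroxy acid; 15 2-(bromomethyl)acryloyl chloride
Product: 17 O6-[2-(bromomethyl)acryloyl] ester with free C14 acid, via mixed anhydride 16 (not isolated)
Conditions: 15 (2.2 equiv), i-Pr2NEt, CH2Cl2, −40 °C; then pyridine, THF/H2O, 0 °C
Reagents that add atoms: water, O
Why: The acid chloride acylates O6 with retention and caps the carboxylate as a mixed anhydride, and mild hydrolysis of the anhydride returns both acids whichever carbonyl water attacks.

**Step 14**
Reactants: 17 O6-[2-(bromomethyl)acryloyl] ester acid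
Product: 18 (6-configured) 3-(bromomethyl)butenolide acid (C7=C11 in the ring, C13H2Br on C11)
Conditions: Hoveyda–Grubbs II (5 mol %), CH2Cl2, 40 °C
Reagents that add atoms: none
Why: Ring-closing metathesis joins the only terminal vinyl group and the acrylate methylene to a five-membered ring, while the trisubstituted and iodo-substituted olefins are too hindered to compete.

**Step 15**
Reactants: 18 3-(bromomethyl)butenolide acid; 19 (tert-butyldimethylsilyloxy)acetaldehyde
Product: 20 seco acid (trans-fused-type α-methylene-γ-lactone; C7 as in 32; C8 carbinol epimeric to 32; O9-TBS)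
Conditions: In powder, THF/sat. aq NH4Cl, rt
Reagents that add atoms: none
Why: In this Barbier allylation the allylindium reacts at its γ-carbon C7 through a closed six-membered transition state on the butenolide face anti to the C6 side chain (C7, trans), and because the ring locks the allyl unit in the E-type geometry it reacts with anti simple diastereoselection (8-epi), the exocyclic methylene arising by allyl transposition.

**Step 16**
Reactants: 20 seco acid
Product: 21 eleven-membered lactone (ring O8, C14, C10, C1–C8; C10–I; CH2OTBS on C8)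
Conditions: MNBA, DMAP, CH2Cl2 (1 mM, slow addition), rt
Reagents that add atoms: none
Why: Shiina mixed-anhydride macrolactonisation acylates the only free hydroxyl (O8) with retention, and the cis-epoxide, the ring-cis C4=C5 and the fused lactone bend the chain so that its ends lie close.

**Step 17**
Reactants: 21 eleven-membered lactone TBS ether
Product: 22 eleven-membered lactone with C9H2OH on C8
Conditions: HF·pyridine, pyridine, THF, 0 °C
Reagents that add atoms: none
Why: Buffered HF removes the primary silyl ether in a non-basic medium, which suppresses the O8 to O9 acyl shift that an alkoxide would trigger.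

**Step 18**
Reactants: 22 eleven-membered lactone primary alcohol
Product: 23 eleven-membered lactone aldehyde (C9 = CHO on C8, C10–I)
Conditions: Dess–Martin periodinane, pyridine, CH2Cl2, 0 °C
Reagents that add atoms: none
Why: Neutral oxidation gives the α-acyloxy aldehyde without epimerising C8, and it is used at once.

**Step 19**
Reactants: 23 eleven-membered lactone aldehyde
Product: 24 ten-membered carbocycle bridged by the C14(=O)–O8 γ-lactone, free 9-OH (C9 as in 32, C8 epimeric)
Conditions: CrCl2 (10 equiv), NiCl2 (0.1 equiv), DMSO/THF, 2 mM, rt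
Reagents that add atoms: none
Why: Ni(0) inserts into the C10–I bond, hands the carbon over to Cr(III), and the alkenylchromium adds to the C9 aldehyde with retention at C10, so C2 stays cis to the new C9 substituent and trans to C14. The closest known reaction type is the intramolecular Nozaki–Hiyama–Kishi coupling of an alkenyl iodide with an aldehyde, which tolerates esters, lactones and epoxides. Only a five-membered ring has to be closed (5-exo-trig, C10–C14–O8–C8–C9), but the same bond closes the carbocycle C1–C10: C9 enters the large ring while C14 and O8 drop out of it (11 → 10), so the strain of the ten-membered ring is paid in an irreversible C–C bond formation between atoms that the lactone already holds 1,5 to each other. C9 is the only new stereocentre: the aldehyde should react in the rotamer that turns its chromium-bearing oxygen to the open face of the nascent γ-lactone, anti to C7, and with the 8-epi configuration of 23 this is the natural configuration at C9. The step needs chemoselectivity for the C(sp2)–I bond over the acrylate, enoate and vinyl-epoxide units, which Cr(II) leaves alone, and intramolecular rather than intermolecular addition, which the 1,5 relation and the dilution secure.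

**Step 20**
Reactants: 24 bridged carbocycle with 9-OH; 25 (R)-2-methylbutanoic acid
Product: 26 9-O-[(R)-2-methylbutanoyl] bridged carbocycle
Conditions: DCC, DMAP (cat.), CH2Cl2, 0 °C to rt
Reagents that add atoms: none
Why: Steglich esterification meets a single free hydroxyl on the open face, O8 still being tied up in the bridge, so O8 and O9 are told apart without protecting groups.

**Step 21**
Reactants: 26 9-O-acyl bridged carbocycle
Product: 27 8-epi-8-hydroxy C14 methyl ester (monocarbocyclic ten-membered ring)
Conditions: K2CO3 (0.1 equiv), MeOH, −10 °C; AcOH quench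
Reagents that add atoms: methanol, CO
Why: In this base-catalysed transesterification methoxide opens the strained bridging lactone (s-cis ester across C8/C10 with an sp2 bridgehead) faster than the hindered 2-methylbutanoate, and the fused 6,12-lactone re-closes if opened, so the helper bridge becomes the CO2Me group and the free O8–H.

**Step 22**
Reactants: 28 methyl angelate
Product: 29 (Z)-2-methylbut-2-en-1-ol
Conditions: DIBAL-H, CH2Cl2, −78 to 0 °C
Reagents that add atoms: none
Why: 1,2-Reduction of the enoate gives the allylic alcohol with the Z geometry intact.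

**Step 23**
Reactants: 29 (Z)-2-methylbut-2-en-1-ol
Product: 30 [(2R,3S)-2,3-dimethyloxiran-2-yl]methanol
Conditions: Ti(Oi-Pr)4 (cat.), D-(−)-DET (cat.), t-BuOOH, 4 Å MS, CH2Cl2, −20 °C
Reagents that add atoms: tert-butyl hydroperoxide, CC(C)(C)OO
Why: Sharpless asymmetric epoxidation with D-(−)-DET sets both epoxide centres, and the Z olefin fixes CH2OH cis to the C3 methyl group.

**Step 24**
Reactants: 30 [(2R,3S)-2,3-dimethyloxiran-2-yl]methanol
Product: 31 (2S,3S)-2,3-dimethyloxirane-2-carboxylic acid
Conditions: TEMPO (cat.), PhI(OAc)2, MeCN/H2O, rt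
Reagents that add atoms: water, O
Why: Oxoammonium oxidation through the aldehyde hydrate gives the acid without touching the epoxide; only the descriptor at C2 changes, not the spatial arrangement.

**Step 25**
Reactants: 27 8-epi-8-hydroxy methyl ester; 31 (2S,3S)-2,3-dimethyloxirane-2-carboxylic acid
Product: 32 target CNP0485260.1
Conditions: PPh3, DIAD, toluene, 0 °C to rt
Reagents that add atoms: none
Why: Mitsunobu esterification displaces the activated 8α-oxygen by the carboxylate with inversion to give the 8β-ester, and the cis-placed O9 ester cannot take part from the rear side.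

**Compound list**
1 | but-2-yn-1-ol | CC#CCO | starting material
2 | (Z)-3-iodobut-2-en-1-ol | OC/C=C(/C)I | intermediate
3 | TBS ether of 2 | CC(C)(C)[Si](C)(C)OC/C=C(/C)I | intermediate
4 | prop-2-yn-1-ol | C#CCO | starting material
5 | (4Z)-6-(TBSO)-4-methylhex-4-en-2-yn-1-ol | CC(C)(C)[Si](C)(C)OC/C=C(/C)C#CCO | intermediate
6 | (2Z,4Z)-6-(TBSO)-4-methylhexa-2,4-dien-1-ol | CC(C)(C)[Si](C)(C)OC/C=C(/C)\C=C/CO | intermediate
7 | cis-epoxy alcohol | CC(C)(C)[Si](C)(C)OC/C=C(/C)[C@@H]1O[C@@H]1CO | intermediate
8 | cis-epoxy aldehyde | CC(C)(C)[Si](C)(C)OC/C=C(/C)[C@@H]1O[C@@H]1C=O | intermediate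
9 | (Z)-α-iodoenoate, O6-TBS | CC(C)(C)[Si](C)(C)OC/C=C(/C)[C@@H]1O[C@@H]1/C=C(/C(=O)OC)I | intermediate
10 | iodoenoate allylic alcohol | OC/C=C(/C)[C@@H]1O[C@@H]1/C=C(/C(=O)OC)I | intermediate
11 | iodoenoate (Z)-enal | O=C/C=C(/C)[C@@H]1O[C@@H]1/C=C(/C(=O)OC)I | intermediate
12 | (6S)-divinyl carbinol methyl ester | O[C@@H](C=C)/C=C(/C)[C@@H]1O[C@@H]1/C=C(/C(=O)OC)I | intermediate
13 | (6S)-hydroxy acid | O[C@@H](C=C)/C=C(/C)[C@@H]1O[C@@H]1/C=C(/C(=O)O)I | intermediate
14 | 2-(bromomethyl)acrylic acid | C=C(CBr)C(=O)O | starting material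
15 | 2-(bromomethyl)acryloyl chloride | C=C(CBr)C(=O)Cl | intermediate
16 | O6 ester, C14 mixed anhydride | C=C(CBr)C(=O)O[C@@H](C=C)/C=C(/C)[C@@H]1O[C@@H]1/C=C(/C(=O)OC(=O)C(=C)CBr)I | intermediate
17 | O6-[2-(bromomethyl)acryloyl] ester acid | C=C(CBr)C(=O)O[C@@H](C=C)/C=C(/C)[C@@H]1O[C@@H]1/C=C(/C(=O)O)I | intermediate
18 | 3-(bromomethyl)butenolide acid | O=C1O[C@H](/C=C(/C)[C@@H]2O[C@@H]2/C=C(/C(=O)O)I)C=C1CBr | intermediate
19 | (tert-butyldimethylsilyloxy)acetaldehyde | CC(C)(C)[Si](C)(C)OCC=O | starting material
20 | seco acid (8-epi) | C=C1C(=O)O[C@H](/C=C(/C)[C@@H]2O[C@@H]2/C=C(/C(=O)O)I)[C@H]1[C@@H](O)CO[Si](C)(C)C(C)(C)C | intermediate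
21 | eleven-membered lactone, O9-TBS | C=C1C(=O)O[C@@H]2/C=C(/C)[C@@H]3O[C@@H]3/C=C(I)/C(=O)O[C@@H](CO[Si](C)(C)C(C)(C)C)[C@@H]12 | intermediate
22 | eleven-membered lactone alcohol | C=C1C(=O)O[C@@H]2/C=C(/C)[C@@H]3O[C@@H]3/C=C(I)/C(=O)O[C@@H](CO)[C@@H]12 | intermediate
23 | eleven-membered lactone aldehyde | C=C1C(=O)O[C@@H]2/C=C(/C)[C@@H]3O[C@@H]3/C=C(I)/C(=O)O[C@@H](C=O)[C@@H]12 | intermediate
24 | bridged ten-membered carbocycle, 9-OH | C=C1C(=O)O[C@@H]2/C=C(/C)[C@@H]3O[C@@H]3/C=C4/C(=O)O[C@@H]([C@H]4O)[C@@H]12 | intermediate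
25 | (R)-2-methylbutanoic acid | CC[C@@H](C)C(=O)O | starting material
26 | 9-O-acyl bridged carbocycle | C=C1C(=O)O[C@@H]2/C=C(/C)[C@@H]3O[C@@H]3/C=C4/C(=O)O[C@@H]([C@H]4OC(=O)[C@H](C)CC)[C@@H]12 | intermediate
27 | 8-epi-8-hydroxy methyl ester | C=C1C(=O)O[C@@H]2/C=C(/C)[C@@H]3O[C@@H]3/C=C(/C(=O)OC)[C@H](OC(=O)[C@H](C)CC)[C@H](O)[C@@H]12 | intermediate
28 | methyl angelate | C/C=C(/C)C(=O)OC | starting material
29 | (Z)-2-methylbut-2-en-1-ol | C/C=C(/C)CO | intermediate
30 | [(2R,3S)-2,3-dimethyloxiran-2-yl]methanol | OC[C@@]1(C)O[C@H]1C | intermediate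
31 | (2S,3S)-2,3-dimethyloxirane-2-carboxylic acid | OC(=O)[C@@]1(C)O[C@H]1C | intermediate
32 | CNP0485260.1 | C=C1C(=O)O[C@@H]2/C=C(/C)[C@@H]3O[C@@H]3/C=C(/C(=O)OC)[C@H](OC(=O)[C@H](C)CC)[C@@H](OC(=O)[C@@]3(C)O[C@H]3C)[C@@H]12 | target

**Totals:** 25 steps. The longest linear sequence is 21 steps (steps 1–11, 13–21, 25).

**Steps most likely to fail**

1. **Step 19.**
   - Risk: the lactone must turn into its s-cis ester form before C10 can reach C9. Protonation of the alkenylchromium, or its 1,4-elimination with opening of the neighbouring epoxide, may outrun the addition.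
   - Fallback (from 23, back at 24): the iodine is removed on purpose by protonolysis of the alkenylchromium (CrCl2, cat. NiCl2, DMF/H2O). This gives the (E)-enoate aldehyde F1.
   - The same C9–C10 bond is then made without an organometal, by a phosphine-mediated intramolecular Morita–Baylis–Hillman reaction (PMe3, THF/t-BuOH). Conjugate addition at C1, aldol closure of the five-membered ring and loss of the phosphine return to 24.

2. **Step 16.**
   - Risk: acylation of the hindered C8 hydroxyl in a medium ring may lose out to oligomerisation, or to migration of the fused lactone from O6 to O8.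
   - Fallback (from 20, back at 32): the bridge is given up. The acid is methylated (TMSCHN2) to the hydroxy methyl ester F2.
   - O8 is esterified with inversion by 31 (PPh3, DIAD) to the 8β-epoxyangelate F3.
   - Buffered HF gives the primary alcohol F4, and Dess–Martin oxidation gives the aldehyde F5.
   - A direct Nozaki–Hiyama–Kishi macrocyclisation closes the ten-membered ring. Felkin–Anh addition anti to the C8–O bond should give the 9-epi alcohol F6.
   - A Mitsunobu esterification of F6 with 25 inverts C9 and gives 32.

3. **Step 25.**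
   - Risk: substitution at C8, flanked by the branched C7 and the acyloxy-bearing C9, may be slower than elimination towards C7 or may not start at all.
   - Fallback (from 27, back at 32): the inversion is done by redox. Dess–Martin oxidation gives the C8 ketone F7.
   - Non-chelating 1,2-reduction (NaBH4, CeCl3, MeOH, −78 °C) with hydride anti to the C9–O bond should give the 8,9-syn 8β-alcohol F8.
   - F8 is acylated with retention by 31 under Yamaguchi conditions (2,4,6-trichlorobenzoyl chloride, Et3N, DMAP) to give 32.

**Further compounds**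
F1 | step 19 | des-iodo (E)-enoate eleven-membered lactone aldehyde | C=C1C(=O)O[C@@H]2/C=C(/C)[C@@H]3O[C@@H]3/C=C/C(=O)O[C@@H](C=O)[C@@H]12
F2 | step 16 | methyl ester of 20 | C=C1C(=O)O[C@H](/C=C(/C)[C@@H]2O[C@@H]2/C=C(/C(=O)OC)I)[C@H]1[C@@H](O)CO[Si](C)(C)C(C)(C)C
F3 | step 16 | open-chain 8β-epoxyangelate, O9-TBS | C=C1C(=O)O[C@H](/C=C(/C)[C@@H]2O[C@@H]2/C=C(/C(=O)OC)I)[C@H]1[C@H](OC(=O)[C@@]3(C)O[C@H]3C)CO[Si](C)(C)C(C)(C)C
F4 | step 16 | open-chain 8β-epoxyangelate primary alcohol | C=C1C(=O)O[C@H](/C=C(/C)[C@@H]2O[C@@H]2/C=C(/C(=O)OC)I)[C@H]1[C@H](OC(=O)[C@@]3(C)O[C@H]3C)CO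
F5 | step 16 | open-chain 8β-epoxyangelate aldehyde | C=C1C(=O)O[C@H](/C=C(/C)[C@@H]2O[C@@H]2/C=C(/C(=O)OC)I)[C@H]1[C@H](OC(=O)[C@@]3(C)O[C@H]3C)C=O
F6 | step 16 | 9-epi-9-hydroxy 8β-epoxyangelate carbocycle | C=C1C(=O)O[C@@H]2/C=C(/C)[C@@H]3O[C@@H]3/C=C(/C(=O)OC)[C@@H](O)[C@@H](OC(=O)[C@@]3(C)O[C@H]3C)[C@@H]12
F7 | step 25 | C8 ketone | C=C1C(=O)O[C@@H]2/C=C(/C)[C@@H]3O[C@@H]3/C=C(/C(=O)OC)[C@H](OC(=O)[C@H](C)CC)C(=O)[C@@H]12
F8 | step 25 | 8β-alcohol | C=C1C(=O)O[C@@H]2/C=C(/C)[C@@H]3O[C@@H]3/C=C(/C(=O)OC)[C@H](OC(=O)[C@H](C)CC)[C@@H](O)[C@@H]12
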